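**Retrosynthetic overview**
1. Target 25 ⇐ peracid epoxidation of the Z‑C1=C10 olefin 24 ⇐ C1 ketone 22 (Felkin reduction, anti‑dehydration) ⇐ double angeloylation of epoxy diol 19 with two molecules of angelic acid.
2. 4,5‑Epoxide and 6‑OH ⇐ cis‑4,5‑diol beside the C6 ketone of the ten‑membered diketone 17 (closure with inversion at C5, then chelation‑controlled reduction).
3. Ten‑membered ring ⇐ ozonolysis of the tetrasubstituted C1=C6 ring‑fusion alkene of bicyclic diol 16 ⇐ deconjugated enone 14 ⇐ Birch reduction of the anisole ring of tetralin lactone 10 (methoxy carbon = C4); this dearomatisation is the key step.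
4. 10 ⇐ anti aldol of 2‑tetralone 4 with methyl pyruvate, directed reduction, lactonisation; 4 ⇐ (3‑methoxyphenyl)acetic acid + propene.
5. Ring order: tetralone carbocycle (step 1) → γ‑lactone (3) → arene dearomatised (4) → ten‑membered ring (7) → 4,5‑epoxide (8) → 1,10‑epoxide (13).

Assumption: locants C1–C15 are the germacrane numbering of the target (C12 = lactone carbonyl) and are used for all intermediates. C10 of 4–23 is a 1:1 mixture of epimers from step 1 that is erased in step 12. The route is a design on paper and has not been run.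

**Step 1**
Reactants: 1 (3‑methoxyphenyl)acetic acid; 2 propene
Product: 4 7‑methoxy‑4‑methyl‑3,4‑dihydronaphthalen‑2(1H)‑one (racemic), via (3‑methoxyphenyl)acetyl chloride 3 (not isolated)
Conditions: SOCl2, CH2Cl2, 40 °C; then propene (1 atm), AlCl3, CH2Cl2, −10 °C to rt; ice/HCl
Reagents that add atoms: none
Why: The acid chloride acylates propene at its terminal carbon and the secondary cation closes onto the ring para to OMe (Friedel–Crafts acylation–cycloalkylation, the Burckhalter–Campbell 2‑tetralone synthesis); the methyl‑bearing carbon (future C10) is racemic and later becomes sp2.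

**Step 2**
Reactants: 4 7‑methoxy‑4‑methyl‑3,4‑dihydronaphthalen‑2(1H)‑one; 5 methyl pyruvate
Product: 8 methyl (2R)‑2‑hydroxy‑2‑[(1S)‑7‑methoxy‑4‑methyl‑2‑oxo‑1,2,3,4‑tetrahydronaphthalen‑1‑yl]propanoate, via silyl enol ether 6 (not isolated), via O‑silyl aldol adduct 7 (not isolated)
Conditions: TMSOTf, Et3N, CH2Cl2, 0 °C, filter; then 5, Sn(OTf)2 (10 mol %), 2,2'‑isopropylidenebis(4‑benzyl‑2‑oxazoline) (11 mol %, one enantiomer, selected for the 11R product), CH2Cl2, −78 °C; 1 M HCl/THF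
Reagents that add atoms: none
Why: Soft enolisation gives only the arene‑conjugated silyl enol ether at the benzylic carbon, and a catalytic asymmetric anti‑selective Mukaiyama aldol addition to chelated pyruvate on the Sn(OTf)2–bis(oxazoline) Lewis acid sets C11 (R) and, anti to its hydroxyl, C7.

**Step 3**
Reactants: 8 methyl (2R)‑2‑hydroxy‑2‑[(1S)‑7‑methoxy‑4‑methyl‑2‑oxo‑1,2,3,4‑tetrahydronaphthalen‑1‑yl]propanoate
Product: 10 (1R,3aR,9bR)‑1‑hydroxy‑8‑methoxy‑1,5‑dimethyl‑3a,4,5,9b‑tetrahydronaphtho[2,1‑b]furan‑2(1H)‑one (trans‑fused lactone), via diol ester 9 (not isolated)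
Conditions: Me4NBH(OAc)3, MeCN/AcOH, −30 °C; then PPTS, benzene, 60 °C
Reagents that add atoms: none
Why: Saksena–Evans hydroxyl‑directed reduction delivers hydride from the C11–O‑bound acetoxyborohydride to the face of the C8 ketone that carries the side chain, so C8–OH ends trans to it (8R), and acid‑catalysed lactonisation closes the trans‑fused γ‑lactone.

**Step 4**
Reactants: 10 (1R,3aR,9bR)‑1‑hydroxy‑8‑methoxy‑1,5‑dimethyl‑3a,4,5,9b‑tetrahydronaphtho[2,1‑b]furan‑2(1H)‑one
Product: 14 (1R,3aR,9bR)‑1‑hydroxy‑1,5‑dimethyl‑3a,4,5,6,7,9b‑hexahydronaphtho[2,1‑b]furan‑2,8(1H,9H)‑dione (C4 ketone with C1=C6 ring‑fusion alkene), via lithium hydroxy carboxylate 11 (not isolated), via dihydroanisole enol ether 12 (not isolated), via keto hydroxy acid 13 (not isolated)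
Conditions: LiOH, THF/H2O, rt; dry; Li, NH3(l), THF, t‑BuOH, −78 to −33 °C; NH4Cl; oxalic acid, H2O/THF, rt; EDC·HCl, CH2Cl2, 0 °C
Reagents that add atoms: water, O; lithium hydroxide, [Li+].[OH-] (its oxygen is scrambled into the lactone carbonyl)
Why: This is the key step: with the lactone masked as its carboxylate, Birch reduction breaks the aromaticity of the anisole ring and protonates the two unsubstituted ortho/meta carbons (as with 6‑methoxytetralin), leaving the enol ether (mild oxalic acid hydrolysis gives the unconjugated C4 ketone) and the tetrasubstituted C1=C6 alkene that is cut in step 7; carbodiimide relactonisation restores the trans lactone with C7, C8 and C11 untouched.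

**Step 5**
Reactants: 14 (1R,3aR,9bR)‑1‑hydroxy‑1,5‑dimethyl‑3a,4,5,6,7,9b‑hexahydronaphtho[2,1‑b]furan‑2,8(1H,9H)‑dione
Product: 15 (1R,3aR,9R,9bR)‑1,9‑dihydroxy‑1,5‑dimethyl‑3a,4,5,6,7,9b‑hexahydronaphtho[2,1‑b]furan‑2,8(1H,9H)‑dione (5R‑hydroxy ketone)
Conditions: LiN(SiMe3)2 (2.2 equiv), THF, −78 °C; (camphorsulfonyl)oxaziridine of the appropriate hand for the 5R alcohol, −78 °C; NH4Cl
Reagents that add atoms: (camphorsulfonyl)oxaziridine, CC1(C)C2CCC13CS(=O)(=O)N4OC34C2
Why: Only C5 is both α to the ketone and allylic, and its dienolate is hydroxylated at the α‑carbon by the chiral N‑sulfonyloxaziridine (Davis oxidation, reagent‑controlled face) to give the 5R alcohol without moving the C1=C6 alkene.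

**Step 6**
Reactants: 15 (1R,3aR,9R,9bR)‑1,9‑dihydroxy‑1,5‑dimethyl‑3a,4,5,6,7,9b‑hexahydronaphtho[2,1‑b]furan‑2,8(1H,9H)‑dione
Product: 16 (1R,3aR,8S,9R,9bR)‑1,8,9‑trihydroxy‑1,5,8‑trimethyl‑3a,4,5,6,7,8,9,9b‑octahydronaphtho[2,1‑b]furan‑2(1H)‑one (cis‑4,5‑diol)
Conditions: MeMgBr (3.5 equiv), THF, −78 °C; NH4Cl
Reagents that add atoms: methylmagnesium bromide, C[Mg]Br
Why: Chelation‑controlled Grignard addition (Cram chelate between the C5 alkoxide and the ketone) brings methyl in anti to the C5 oxygen, so the tertiary C4–OH is cis to C5–OH (4S); the ketone reacts far faster than the lactone at −78 °C.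

**Step 7**
Reactants: 16 (1R,3aR,8S,9R,9bR)‑1,8,9‑trihydroxy‑1,5,8‑trimethyl‑3a,4,5,6,7,8,9,9b‑octahydronaphtho[2,1‑b]furan‑2(1H)‑one
Product: 17 (4S,5S,7R,8R,11R)‑4,5,11‑trihydroxy‑1,6‑dioxogermacran‑8,12‑olide (ten‑membered diketone)
Conditions: O3, CH2Cl2/MeOH, −78 °C; Me2S, −78 °C to rt
Reagents that add atoms: ozone, [O-][O+]=O
Why: Ozonolysis with reductive work‑up cleaves the only C=C bond, the tetrasubstituted ring‑fusion alkene, and so opens the bicyclic core to the ten‑membered 1,6‑diketone (ring expansion by alkene cleavage) with every stereocentre untouched.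

**Step 8**
Reactants: 17 (4S,5S,7R,8R,11R)‑4,5,11‑trihydroxy‑1,6‑dioxogermacran‑8,12‑olide
Product: 18 (4S,5R,7R,8R,11R)‑4,5‑epoxy‑11‑hydroxy‑1,6‑dioxogermacran‑8,12‑olide
Conditions: PPh3, DIAD, THF, 0 °C to rt
Reagents that add atoms: none
Why: Mitsunobu cyclodehydration activates the secondary C5–OH and the tertiary C4 oxygen displaces it with inversion (SN2), which from the cis‑diol gives the trans‑disposed 4,5‑epoxide (C3 and C6 trans), because the anti alignment is reachable only once the former ring bond is gone.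

**Step 9**
Reactants: 18 (4S,5R,7R,8R,11R)‑4,5‑epoxy‑11‑hydroxy‑1,6‑dioxogermacran‑8,12‑olide
Product: 19 (4S,5S,6S,7R,8R,11R)‑4,5‑epoxy‑6,11‑dihydroxy‑1‑oxogermacran‑8,12‑olide
Conditions: Zn(BH4)2 (limiting), Et2O, −40 °C; NH4Cl
Reagents that add atoms: none
Why: Chelation‑controlled reduction of the α,β‑epoxy ketone with Zn(BH4)2 (zinc bridging epoxide and carbonyl oxygens) gives the erythro epoxy alcohol (6S), and the chelated ketone reacts before the unactivated C1 ketone.

**Step 10**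
Reactants: 19 (4S,5S,6S,7R,8R,11R)‑4,5‑epoxy‑6,11‑dihydroxy‑1‑oxogermacran‑8,12‑olide; 20 angelic acid [(Z)‑2‑methylbut‑2‑enoic acid] (3 equiv used; two molecules are built into the product, one per hydroxyl)
Product: 22 (4S,5S,6S,7S,8R,11R)‑6,11‑bis(angeloyloxy)‑4,5‑epoxy‑1‑oxogermacran‑8,12‑olide, via angelic 2,4,6‑trichlorobenzoic anhydride 21 (not isolated)
Conditions: 20 (3 equiv), 2,4,6‑trichlorobenzoyl chloride (3 equiv), Et3N (3 equiv), toluene, rt; then 19, toluene, 80 °C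
Reagents that add atoms: angelic acid (the second molecule of 20, which supplies the second angeloyl group), C/C=C(/C)C(=O)O
Why: Yamaguchi‑type esterification in which two molecules of mixed anhydride 21 each transfer one angeloyl group at the less hindered carbonyl, run hot and without DMAP so that the Z‑enoate does not isomerise to the tiglate, acylates first the secondary C6–OH and then the tertiary C11–OH.

**Step 11**
Reactants: 22 (4S,5S,6S,7S,8R,11R)‑6,11‑bis(angeloyloxy)‑4,5‑epoxy‑1‑oxogermacran‑8,12‑olide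
Product: 23 6,11‑bis(angeloyloxy)‑4,5‑epoxy‑1‑hydroxygermacran‑8,12‑olide (Felkin alcohols of both C10 epimers)
Conditions: NaBH4, MeOH/CH2Cl2, −40 °C
Reagents that add atoms: none
Why: Felkin–Anh hydride addition to the α‑methyl ketone (C9 chain anti to the incoming hydride) sets C1 relative to C10 in the same sense for both C10 epimers, and borohydride leaves esters, lactone and epoxide alone.

**Step 12**
Reactants: 23 6,11‑bis(angeloyloxy)‑4,5‑epoxy‑1‑hydroxygermacran‑8,12‑olide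
Product: 24 (1(10)Z,4S,5S,6S,7S,8R,11R)‑6,11‑bis(angeloyloxy)‑4,5‑epoxygermacr‑1(10)‑en‑8,12‑olide
Conditions: Ph2S[OC(CF3)2Ph]2, CH2Cl2, 0 °C to rt
Reagents that add atoms: none
Why: Dehydration with the diaryldialkoxysulfurane (Martin dehydration) is an anti‑periplanar E2 elimination of the C1 oxysulfonium and the tertiary C10–H, which from the Felkin alcohol of either C10 epimer places C2 and C9 cis and gives the more substituted Z‑C1=C10 olefin.

**Step 13**
Reactants: 24 (1(10)Z,4S,5S,6S,7S,8R,11R)‑6,11‑bis(angeloyloxy)‑4,5‑epoxygermacr‑1(10)‑en‑8,12‑olide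
Product: 25 CNP0219924.1 [(1R,4S,5S,6S,7S,8R,10S,11R)‑6,11‑bis(angeloyloxy)‑1,10:4,5‑diepoxygermacran‑8,12‑olide]
Conditions: mCPBA, NaHCO3, CH2Cl2, 0 °C
Reagents that add atoms: 3‑chloroperoxybenzoic acid, OOC(=O)c1cccc(Cl)c1
Why: Prilezhaev epoxidation occurs at the electron‑rich ring olefin (the conjugated angelate olefins are too electron‑poor) and is expected on the exposed outer face of the folded ten‑membered ring, as is general for germacranolides, giving the cis 1R,10S epoxide.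

**Compound list**
1 | (3‑methoxyphenyl)acetic acid | COc1cccc(CC(=O)O)c1 | starting material
2 | propene | CC=C | starting material
3 | (3‑methoxyphenyl)acetyl chloride | COc1cccc(CC(=O)Cl)c1 | intermediate
4 | 7‑methoxy‑4‑methyl‑3,4‑dihydronaphthalen‑2(1H)‑one (racemic) | COc1ccc2c(c1)CC(=O)CC2C | intermediate
5 | methyl pyruvate | CC(=O)C(=O)OC | starting material
6 | trimethylsilyl enol ether of 4 | COc1ccc2c(c1)C=C(O[Si](C)(C)C)CC2C | intermediate
7 | O‑trimethylsilyl ether of aldol adduct 8 | COc1ccc2c(c1)[C@@H]([C@@](C)(O[Si](C)(C)C)C(=O)OC)C(=O)CC2C | intermediate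
8 | methyl (2R)‑2‑hydroxy‑2‑[(1S)‑7‑methoxy‑4‑methyl‑2‑oxo‑1,2,3,4‑tetrahydronaphthalen‑1‑yl]propanoate (C10 epimers) | COc1ccc2c(c1)[C@@H]([C@@](C)(O)C(=O)OC)C(=O)CC2C | intermediate
9 | methyl (2R)‑2‑hydroxy‑2‑[(1R,2R)‑2‑hydroxy‑7‑methoxy‑4‑methyl‑1,2,3,4‑tetrahydronaphthalen‑1‑yl]propanoate | COc1ccc2c(c1)[C@@H]([C@@](C)(O)C(=O)OC)[C@H](O)CC2C | intermediate
10 | (1R,3aR,9bR)‑1‑hydroxy‑8‑methoxy‑1,5‑dimethyl‑3a,4,5,9b‑tetrahydronaphtho[2,1‑b]furan‑2(1H)‑one | COc1ccc2c(c1)[C@@H]1[C@H](OC(=O)[C@]1(C)O)CC2C | intermediate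
11 | lithium salt of the hydroxy acid from 10 | COc1ccc2c(c1)[C@@H]([C@@](C)(O)C(=O)[O-])[C@H](O)CC2C.[Li+] | intermediate
12 | 2,5‑dihydroanisole (enol ether) carboxylate from Birch reduction of 11 | COC1=CCC2=C(C1)[C@@H]([C@@](C)(O)C(=O)[O-])[C@H](O)CC2C.[Li+] | intermediate
13 | keto hydroxy acid from hydrolysis of 12 | CC1C[C@@H](O)[C@H]([C@@](C)(O)C(=O)O)C2=C1CCC(=O)C2 | intermediate
14 | (1R,3aR,9bR)‑1‑hydroxy‑1,5‑dimethyl‑3a,4,5,6,7,9b‑hexahydronaphtho[2,1‑b]furan‑2,8(1H,9H)‑dione | CC1C[C@H]2OC(=O)[C@](C)(O)[C@@H]2C2=C1CCC(=O)C2 | intermediate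
15 | (1R,3aR,9R,9bR)‑1,9‑dihydroxy analogue of 14 (5R‑hydroxy ketone) | CC1C[C@H]2OC(=O)[C@](C)(O)[C@@H]2C2=C1CCC(=O)[C@@H]2O | intermediate
16 | (1R,3aR,8S,9R,9bR)‑1,8,9‑trihydroxy‑1,5,8‑trimethyl‑3a,4,5,6,7,8,9,9b‑octahydronaphtho[2,1‑b]furan‑2(1H)‑one (cis‑4,5‑diol) | CC1C[C@H]2OC(=O)[C@](C)(O)[C@@H]2C2=C1CC[C@](C)(O)[C@@H]2O | intermediate
17 | (4S,5S,7R,8R,11R)‑4,5,11‑trihydroxy‑1,6‑dioxogermacran‑8,12‑olide | CC1C[C@H]2OC(=O)[C@](C)(O)[C@@H]2C(=O)[C@@H](O)[C@@](C)(O)CCC1=O | intermediate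
18 | (4S,5R,7R,8R,11R)‑4,5‑epoxy‑11‑hydroxy‑1,6‑dioxogermacran‑8,12‑olide | CC1C[C@H]2OC(=O)[C@](C)(O)[C@@H]2C(=O)[C@@H]2O[C@@]2(C)CCC1=O | intermediate
19 | (4S,5S,6S,7R,8R,11R)‑4,5‑epoxy‑6,11‑dihydroxy‑1‑oxogermacran‑8,12‑olide | CC1C[C@H]2OC(=O)[C@](C)(O)[C@@H]2[C@H](O)[C@@H]2O[C@@]2(C)CCC1=O | intermediate
20 | angelic acid | C/C=C(/C)C(=O)O | starting material
21 | angelic 2,4,6‑trichlorobenzoic anhydride | C/C=C(/C)C(=O)OC(=O)c1c(Cl)cc(Cl)cc1Cl | intermediate
22 | (4S,5S,6S,7S,8R,11R)‑6,11‑bis(angeloyloxy)‑4,5‑epoxy‑1‑oxogermacran‑8,12‑olide | CC1C[C@H]2OC(=O)[C@](C)(OC(=O)/C(C)=C\C)[C@@H]2[C@H](OC(=O)/C(C)=C\C)[C@@H]2O[C@@]2(C)CCC1=O | intermediate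
23 | 6,11‑bis(angeloyloxy)‑4,5‑epoxy‑1‑hydroxygermacran‑8,12‑olide (Felkin alcohols, C1/C10 pairs) | CC1C[C@H]2OC(=O)[C@](C)(OC(=O)/C(C)=C\C)[C@@H]2[C@H](OC(=O)/C(C)=C\C)[C@@H]2O[C@@]2(C)CCC1O | intermediate
24 | (1(10)Z,4S,5S,6S,7S,8R,11R)‑6,11‑bis(angeloyloxy)‑4,5‑epoxygermacr‑1(10)‑en‑8,12‑olide | C/C1=C/CC[C@]2(C)O[C@H]2[C@@H](OC(=O)/C(C)=C\C)[C@@H]2[C@@H](C1)OC(=O)[C@]2(C)OC(=O)/C(C)=C\C | intermediate
25 | CNP0219924.1 | C/C=C(/C)C(=O)O[C@H]1[C@@H]2[C@@H](C[C@]3(C)O[C@@H]3CC[C@]3(C)O[C@@H]13)OC(=O)[C@]2(C)OC(=O)/C(C)=C\C | target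

**Step count and risks**
Total steps: 13. Longest linear sequence: 13 steps (1 → 25).

Step 10 (double angeloylation, including the hindered tertiary C11–OH, with risk of Z→E isomerisation). The fallback sets out from 19 and comes back at 22. Both hydroxyls are acylated with 2‑[bis(2,2,2‑trifluoroethoxy)phosphoryl]propanoyl chloride (2.5 equiv, pyridine, DMAP; this saturated acyl group cannot isomerise) to give the bis(phosphonopropanoate) F1. A Still–Gennari olefination with acetaldehyde (KN(SiMe3)2, 18‑crown‑6, THF, −78 °C) then builds both Z‑2‑methylbut‑2‑enoates on the substrate, which is 22.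

Step 12 (the dehydration may give the C1=C2 olefin or an E/Z mixture). The fallback sets out from 22 and comes back at 25. The ketone is brominated at its more substituted α‑carbon C10 (PhNMe3Br3, THF, CaCO3 buffer, 0 °C), on the face left open by the ring conformation, to give the α‑bromo ketone F2. Polar Felkin–Anh reduction with NaBH4 (bromine anti to the hydride) gives the bromohydrin F3. K2CO3 in acetone then closes the cis 1,10‑epoxide by intramolecular displacement of bromide with inversion at C10, giving 25 without passing through 23 and 24.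

Step 13 (the face of epoxidation is set only by the ring conformation and has not been modelled). The fallback sets out from 24 and comes back at 25. If the peracid delivers oxygen to the wrong face, NBS in aqueous DME puts bromine on that same exposed face and water on C10 from the opposite one, giving the 1‑bromo‑10‑hydroxy compound F4. DBU then closes the epoxide on the face opposite to the one the electrophile attacked, which gives 25.

**Further compounds**
F1 | step 10 | 6,11‑bis{2‑[bis(2,2,2‑trifluoroethoxy)phosphoryl]propanoyloxy} analogue of 22 | CC1C[C@H]2OC(=O)[C@](C)(OC(=O)C(C)P(=O)(OCC(F)(F)F)OCC(F)(F)F)[C@@H]2[C@H](OC(=O)C(C)P(=O)(OCC(F)(F)F)OCC(F)(F)F)[C@@H]2O[C@@]2(C)CCC1=O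
F2 | step 12 | 10‑bromo derivative of ketone 22 | C[C@@]1(Br)C[C@H]2OC(=O)[C@](C)(OC(=O)/C(C)=C\C)[C@@H]2[C@H](OC(=O)/C(C)=C\C)[C@@H]2O[C@@]2(C)CCC1=O
F3 | step 12 | 10‑bromo‑1‑hydroxy compound (bromohydrin) from F2 | C[C@@]1(Br)C[C@H]2OC(=O)[C@](C)(OC(=O)/C(C)=C\C)[C@@H]2[C@H](OC(=O)/C(C)=C\C)[C@@H]2O[C@@]2(C)CC[C@H]1O
F4 | step 13 | 1‑bromo‑10‑hydroxy compound (bromohydrin) from 24 | C/C=C(/C)C(=O)O[C@H]1[C@@H]2[C@@H](C[C@](C)(O)[C@@H](Br)CC[C@]3(C)O[C@@H]13)OC(=O)[C@]2(C)OC(=O)/C(C)=C\C
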